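A small charge of solid reagent against a large dose of substrate is where we begin, so we first ask what each flask can end with, and then how fast it gets there.

| flask | substrate | capture agent | solid reagent | free catalyst | temperature | remark | time |
|---|---|---|---|---|---|---|---|
| elm | 0.071 M (fed, over 50 min) | 0.010 M | 0.18 M | 30 mM | −14 °C | run made earlier; the fed solution adds 0.10 times the starting volume |  |
| birch | 0.14 M (fed, over 50 min) | 0.010 M | 0.18 M | 30 mM | 0 °C | run made earlier; the fed solution adds 0.10 times the starting volume |  |
| larch | 0.20 M (fed, over 50 min) | 0.010 M | 0.18 M | 57 mM | −14 °C | run made earlier; the fed solution adds 0.10 times the starting volume |  |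
| Sunday's | 0.20 M (fed, over 50 min) | 0.0100 M | 0.180 M | 30 mM |  | at −20 °C until 10 min, from then on at 5 °C; the fed solution adds 0.10 times the starting volume | 50 min |
| Friday's | 0.12 M (fed, over 50 min) | 0.0100 M | 0.180 M | 100 mM |  | at −20 °C throughout; the fed solution adds 0.10 times the starting volume | 50 min |

| run | time / min | product / % |
|---|---|---|
| elm | 2.00 | 0 |
| elm | 3.00 | 0 |
| elm | 5.00 | 0.6 |
| elm | 8.00 | 2.7 |
| elm | 10.0 | 1.7 |
| elm | 15.0 | 6.9 |
| elm | 25.0 | 22.8 |
| birch | 0.667 | 0 |
| birch | 1.00 | 0.8 |
| birch | 2.00 | 0.1 |
| birch | 3.00 | 0.1 |
| birch | 4.00 | 2.4 |
| birch | 6.00 | 1.8 |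
| birch | 10.0 | 8.0 |
| larch | 5.00 | 0.4 |
| larch | 10.0 | 4.3 |
| larch | 15.0 | 8.5 |
| larch | 20.0 | 18.1 |
| larch | 25.0 | 28.1 |

(readings scatter by 1 percentage point)

1. the flask that ends with the higher amount of product, in percent of the substrate charged, or "neither" when 2 percentage points or less lies between them (Sunday's / Friday's / neither)
2. final product, as a percentage of the substrate charged, in Sunday's
3. final product, as a percentage of the substrate charged, in Friday's

- every charge counts on the volume at the start, and the solution that is fed holds the whole dose
- solid, in amounts per volume of the solution: solid reagent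
- what was read earlier has a scatter of 1 percentage point, one standard deviation
- at the start none of the solid reagent is in solution
- percentages count the whole charge, also what has not yet gone in

We assume that each product takes up one equivalent of solid reagent, which these readings do not test. In Sunday's that gives 90.0% as the solid ceiling, the charge of solid reagent over the charge of substrate, so solid reagent is the limiting reagent there. If the whole charge of capture agent took one equivalent too, our estimate of that ceiling for Sunday's would be 85.0%. In Friday's the same ratio is 150%, with more solid reagent charged than substrate, so we reckon that flask by its dose instead.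

The feed is steady, so we read a lag: the time of a reading minus the feed time that its product would need. The larch run gives 10.9 min at 25.0 min, and the birch run gives 6.00 min at 10.0 min, each a reading that carries the scatter of its product value. Friday's is colder than larch, holds more free catalyst and takes less substrate; we assume that these differences cancel, keep the larch lag, and estimate 78.1% at the end of the feed.

The weak link is Sunday's, which matches neither run: the birch lag would give 88.0% and the larch lag 78.1%. It spends 10 min at −20 °C and the rest at 5 °C, so we take the midpoint lag, 8.47 min. That gives an estimate of 83.0% for Sunday's, less than the lowered estimate of the ceiling. We commit to Sunday's ahead by 4.9 percentage points.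

The forecast differs: Friday's ahead, with 72% (55% to 85%) for Sunday's and 82% (68% to 88%) for Friday's, adding that “the solid limit is inferred, not measured”.

Sunday's ends at 84.3% and Friday's at 78.6%, so Sunday's holds more, and Sunday's stands 12 points above the forecast.

    catalyst intermediate A → catalyst intermediate B (k = 0.140 min⁻¹, Ea = 77.0 kJ mol⁻¹)
    partner + free catalyst → catalyst intermediate A (k = 89.0 L mol⁻¹ min⁻¹, Ea = 45.0 kJ mol⁻¹)
    catalyst intermediate A + capture agent → trapped intermediate (k = 2.00 L mol⁻¹ min⁻¹, Ea = 42.0 kJ mol⁻¹)
    solid reagent ⇌ partner, rate k4*(cs4 - [partner]) while solid is left; crystals form when [partner] > cs4 (solubility = 0.120 M, k = 0.0370 min⁻¹)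
    substrate + catalyst intermediate B → catalyst intermediate C (k = 1.70 L mol⁻¹ min⁻¹, Ea = 38.0 kJ mol⁻¹)
    catalyst intermediate C → free catalyst + product (k = 3.90 min⁻¹, Ea = 62.0 kJ mol⁻¹)
    (constants at −20 °C)

At 50.0 min Sunday's stands 5.7 points under its solid ceiling of 90.0%, with solid reagent at 0% and partner at 0 M. Left for 500 min, it reaches 87.5%, still less than that ceiling. A neighbour of Friday's charged with 0.48 M of substrate has a solid ceiling of 37.5% and ends at 33.4%.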